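**Retrosynthetic overview**

1. Feature: the bridge CH2, C6 and C1 of the filicinic ring (ring A) and the ring-B phenol oxygen lying between the bridge carbon and the butanoyl carbon form the sequence C4–C3–C2–O1 of a coumarin fused to ring B. C5–C4–C3–C2 of ring A with the acetyl group are the chain of an enol lactone, pyran-2,4-dione 18, which already carries the quaternary C4.
2. Key disconnections: C5–C6 and C1–C2 of ring A, both made in step 11 from coumarin 10 and pyrandione 18 (conjugate reduction, lactone-opening C-acylation, Claisen closure); the coumarin C2–O1 bond is the tether that is cut.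
3. Coumarin 10: 2,4,6-trihydroxybutyrophenone → bis-MOM ether → O-prenyl ether → para-Claisen–Cope → ortho-formylation → ylide annulation (pyranone ring, step 5).
4. Pyrandione 18: methyl (S)-3-hydroxybutanoate → two Fráter–Seebach alkylations (methyl, then geranyl; quaternary centre) → oxidation → C-acetylation → enol lactonisation (pyrandione ring, step 10).
5. Ring order: the two lactone rings (steps 5 and 10) are temporary; ring A, the only ring of the target that must be built, closes in step 11 as both lactones open; step 12 removes the MOM groups.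

Key step: step 11

Remark on the chemistry: enolised β-di- and β-triketones are drawn as one tautomer. The descriptor 4R of ring A refers to the drawn 3,5-dihydroxy-dienone form and is the same spatial arrangement as 3S in pyrandione 18 (only the CIP priorities change). Stryker's reagent is counted as six hydrides per hexamer.

**Route**

Step 1
Reactants: 1 2,4,6-trihydroxybutyrophenone
Product: 2 1-[2-hydroxy-4,6-bis(methoxymethoxy)phenyl]butan-1-one
Conditions: MOMCl (2.2 equiv), i-Pr2NEt, CH2Cl2, 0 → 23 °C
Reagents that add atoms: chloromethyl methyl ether, COCCl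
Why: O-alkylation to MOM ethers should take the para hydroxyl and one ortho hydroxyl and then stop, because the remaining ortho hydroxyl is locked in the hydrogen bond to the butanoyl carbonyl, the usual selectivity of phloroacylophenones.

Step 2
Reactants: 2 1-[2-hydroxy-4,6-bis(methoxymethoxy)phenyl]butan-1-one; 3 prenyl bromide
Product: 4 1-[2,4-bis(methoxymethoxy)-6-(3-methylbut-2-enyloxy)phenyl]butan-1-one
Conditions: K2CO3, DMF, 40 °C
Reagents that add atoms: none
Why: Williamson etherification (SN2 at the primary allylic bromide) of the last phenol should give the aryl prenyl ether that the sigmatropic relay of step 3 needs.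

Step 3
Reactants: 4 1-[2,4-bis(methoxymethoxy)-6-(3-methylbut-2-enyloxy)phenyl]butan-1-one
Product: 7 1-[6-hydroxy-2,4-bis(methoxymethoxy)-3-(3-methylbut-2-enyl)phenyl]butan-1-one, via ortho-Claisen dienone 5 (not isolated), via para-dienone 6 (not isolated)
Conditions: N,N-diethylaniline, 200 °C
Reagents that add atoms: none
Why: Aromatic Claisen rearrangement to the only free ortho carbon, Cope rearrangement of the crowded 1,1-dimethylallyl dienone to the para carbon and enolisation (para-Claisen–Cope, known for 2-prenyloxy-4,6-dialkoxyacylbenzenes) should place a normal prenyl group between the two MOM ethers and return the chelated phenol next to the last free ring CH.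

Step 4
Reactants: 7 1-[6-hydroxy-2,4-bis(methoxymethoxy)-3-(3-methylbut-2-enyl)phenyl]butan-1-one
Product: 8 3-butanoyl-2-hydroxy-4,6-bis(methoxymethoxy)-5-(3-methylbut-2-enyl)benzaldehyde
Conditions: MgCl2, Et3N, (CH2O)n, MeCN, reflux
Reagents that add atoms: formaldehyde (as paraformaldehyde), C=O
Why: Magnesium-mediated ortho-formylation (Casnati–Skattebøl: magnesium phenoxide, formaldehyde, then hydride transfer to a second formaldehyde) is specific for the carbon ortho to the free phenol, here the only unsubstituted ring carbon, and its basic medium should leave MOM ethers and the prenyl group intact.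

Step 5
Reactants: 8 3-butanoyl-2-hydroxy-4,6-bis(methoxymethoxy)-5-(3-methylbut-2-enyl)benzaldehyde
Product: 10 8-butanoyl-5,7-bis(methoxymethoxy)-6-(3-methylbut-2-enyl)-2H-chromen-2-one, via ester ylide 9 (not isolated)
Conditions: Ph3P=C=C=O, toluene, 110 °C
Reagents that add atoms: (triphenylphosphoranylidene)ketene (Bestmann ylide), O=C=C=P(c1ccccc1)(c1ccccc1)c1ccccc1
Why: The phenol adds to the ketenylidene ylide to give an ester-stabilised ylide, whose intramolecular Wittig reaction with the neighbouring aldehyde (far more reactive than the hindered butanoyl ketone) should close the pyranone ring of the coumarin under neutral conditions.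

Step 6
Reactants: 11 methyl (3S)-3-hydroxybutanoate
Product: 12 methyl (2S,3S)-3-hydroxy-2-methylbutanoate
Conditions: LDA (2.2 equiv), THF, −78 → −20 °C; MeI, DMPU; aq. NH4Cl
Reagents that add atoms: iodomethane, CI
Why: Fráter–Seebach alkylation: the chelated lithium alkoxide–enolate dianion should be methylated on the face opposite to the C3 methyl group, so C2 is set as S (anti to the hydroxyl) under control of the 3S carbinol centre.

Step 7
Reactants: 12 methyl (2S,3S)-3-hydroxy-2-methylbutanoate; 13 geranyl bromide
Product: 14 methyl (2S,3S)-2-[(2E)-3,7-dimethylocta-2,6-dienyl]-3-hydroxy-2-methylbutanoate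
Conditions: LDA (2.2 equiv), THF–DMPU, −78 → −10 °C; aq. NH4Cl
Reagents that add atoms: none
Why: Second Fráter–Seebach alkylation: the dianion of the α-methyl ester should again be attacked from the face opposite to the C3 methyl of the chelate, so geranyl takes the place the first electrophile took and the quaternary centre forms as 2S under substrate control; a minor epimer would be removed by chromatography.

Step 8
Reactants: 14 methyl (2S,3S)-2-[(2E)-3,7-dimethylocta-2,6-dienyl]-3-hydroxy-2-methylbutanoate
Product: 15 methyl (2S)-2-[(2E)-3,7-dimethylocta-2,6-dienyl]-2-methyl-3-oxobutanoate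
Conditions: Dess–Martin periodinane, CH2Cl2, 23 °C
Reagents that add atoms: none
Why: Dess–Martin oxidation of the secondary alcohol should give the β-keto ester; its quaternary α-carbon cannot enolise, so the remaining stereocentre is configurationally secure.

Step 9
Reactants: 15 methyl (2S)-2-[(2E)-3,7-dimethylocta-2,6-dienyl]-2-methyl-3-oxobutanoate
Product: 16 methyl (2S)-2-[(2E)-3,7-dimethylocta-2,6-dienyl]-2-methyl-3,5-dioxohexanoate
Conditions: MgBr2·OEt2, i-Pr2NEt, 1-acetylbenzotriazole, CH2Cl2, 23 °C
Reagents that add atoms: 1-acetyl-1H-benzotriazole, CC(=O)n1nnc2ccccc21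
Why: Soft-enolisation C-acylation of a ketone with an N-acylbenzotriazole: the magnesium-chelated keto ester can enolise only at its methyl group, and the product 1,3-diketone is held as its magnesium chelate, which should prevent a second acylation.

Step 10
Reactants: 16 methyl (2S)-2-[(2E)-3,7-dimethylocta-2,6-dienyl]-2-methyl-3,5-dioxohexanoate
Product: 18 (3S)-3-[(2E)-3,7-dimethylocta-2,6-dienyl]-3,6-dimethyl-2H-pyran-2,4(3H)-dione, via dioxo acid 17 (not isolated)
Conditions: LiOH, THF–MeOH–H2O, 23 °C; 1 M HCl to pH 3, 0 °C, cold extraction; EDC·HCl, CH2Cl2, 0 °C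
Reagents that add atoms: none
Why: Saponification (assisted by the neighbouring diketonate oxygen) gives a carboxylate–diketonate dianion that resists decarboxylation, and after cold acidification the 3,5-dioxo acid is closed at once by carbodiimide activation and 6-exo-trig attack of the C5 enol oxygen (enol lactonisation), an activated acyl being required because the product is a vinylogous anhydride.

Step 11
Reactants: 10 8-butanoyl-5,7-bis(methoxymethoxy)-6-(3-methylbut-2-enyl)-2H-chromen-2-one; 18 (3S)-3-[(2E)-3,7-dimethylocta-2,6-dienyl]-3,6-dimethyl-2H-pyran-2,4(3H)-dione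
Product: 21 bis(methoxymethyl) ether of the target (ring-B O4 and O6 protected), via copper enolate 19 (not isolated), via acylated dihydrocoumarin 20 (not isolated)
Conditions: [(Ph3P)CuH]6 (0.19 equiv), 18 (1.2 equiv), THF–toluene, −20 → 23 °C; then MgCl2, Et3N, MeCN, 23 °C; aq. NH4Cl
Reagents that add atoms: none
Why: Proposed new method: copper hydride should add to C4 of coumarin 10 (Stryker-type conjugate reduction) and the C3 enolate 19 is acylated in the same flask at the lactone carbonyl of 18, which opens the pyran ring to the diketonate of 20 and forms the C5–C6 bond of ring A. The diketonate carbon of 20 then attacks the aryl lactone carbonyl in a 6-exo-trig Claisen (Dieckmann-type) closure with the ring-B phenoxide as leaving group, which forms the C1–C2 bond, closes the filicinic ring (the only ring made here) and frees the phenol. The closest known reactions are copper hydride reductive aldol and Claisen-type trapping of conjugate-reduction enolates, ring-opening C-acylation of ester enolates by enol lactones, and Claisen cyclisation of tricarbonyl chains onto aryl esters; their combination in one flask on these partners is new. No stereocentre is created: C3 of the dihydrocoumarin ends as an sp2 carbon, and the non-enolisable quaternary centre of 18 is carried over unchanged, its lactone carbonyl becoming C5 and its ketone C3 (hence 4R in 21). The step needs hydride delivery to the coumarin only and enolate attack at C2 of 18; the first is secured because copper hydride leaves the butanoyl ketone, isolated alkenes and the β-alkoxy enone of 18 alone, the second because C4 and C6 of 18 belong to a deactivated vinylogous ester whereas C2 is an activated acyl with a diketonate leaving group. It also needs C- instead of O-acylation in the closure, which magnesium chelation and reversibility should secure: the freed phenoxide can re-open an enol ester, aldol adducts cannot aromatise past the quaternary carbon, only the β-triketone leaves the equilibrium as its stabilised anion, and one hydride equivalent with a weak amine base keeps the β-keto lactone of 20 partly protonated and electrophilic.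

Step 12
Reactants: 21 bis(methoxymethyl) ether of the target
Product: 22 target, (4R)-2-acetyl-6-{[3-butanoyl-2,4,6-trihydroxy-5-(3-methylbut-2-enyl)phenyl]methyl}-4-[(2E)-3,7-dimethylocta-2,6-dienyl]-3,5-dihydroxy-4-methylcyclohexa-2,5-dien-1-one
Conditions: 3 M HCl, MeOH, 23 °C
Reagents that add atoms: none
Why: Acid-catalysed acetal exchange in methanol should remove both MOM groups at room temperature, conditions that ortho-prenyl phenols and the geranyl chain are expected to tolerate, and the quaternary centre is not touched.

**Compound list**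

1 | 2,4,6-trihydroxybutyrophenone | CCCC(=O)c1c(O)cc(O)cc1O | starting material
2 | 1-[2-hydroxy-4,6-bis(methoxymethoxy)phenyl]butan-1-one | CCCC(=O)c1c(O)cc(OCOC)cc1OCOC | intermediate
3 | prenyl bromide (1-bromo-3-methylbut-2-ene) | CC(C)=CCBr | starting material
4 | 1-[2,4-bis(methoxymethoxy)-6-(3-methylbut-2-enyloxy)phenyl]butan-1-one | CCCC(=O)c1c(OCC=C(C)C)cc(OCOC)cc1OCOC | intermediate
5 | ortho-Claisen dienone (not isolated): 2-butanoyl-3,5-bis(methoxymethoxy)-6-(2-methylbut-3-en-2-yl)cyclohexa-2,4-dien-1-one | CCCC(=O)C1=C(OCOC)C=C(OCOC)C(C(C)(C)C=C)C1=O | intermediate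
6 | para-dienone (not isolated): 2-butanoyl-3,5-bis(methoxymethoxy)-4-(3-methylbut-2-enyl)cyclohexa-2,5-dien-1-one | CCCC(=O)C1=C(OCOC)C(CC=C(C)C)C(OCOC)=CC1=O | intermediate
7 | 1-[6-hydroxy-2,4-bis(methoxymethoxy)-3-(3-methylbut-2-enyl)phenyl]butan-1-one | CCCC(=O)c1c(O)cc(OCOC)c(CC=C(C)C)c1OCOC | intermediate
8 | 3-butanoyl-2-hydroxy-4,6-bis(methoxymethoxy)-5-(3-methylbut-2-enyl)benzaldehyde | CCCC(=O)c1c(O)c(C=O)c(OCOC)c(CC=C(C)C)c1OCOC | intermediate
9 | ester ylide (not isolated): 2-butanoyl-6-formyl-3,5-bis(methoxymethoxy)-4-(3-methylbut-2-enyl)phenyl (triphenylphosphoranylidene)acetate | CCCC(=O)c1c(OC(=O)C=P(c2ccccc2)(c2ccccc2)c2ccccc2)c(C=O)c(OCOC)c(CC=C(C)C)c1OCOC | intermediate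
10 | 8-butanoyl-5,7-bis(methoxymethoxy)-6-(3-methylbut-2-enyl)-2H-chromen-2-one | O=C1C=Cc2c(OCOC)c(CC=C(C)C)c(OCOC)c(C(=O)CCC)c2O1 | intermediate
11 | methyl (3S)-3-hydroxybutanoate | C[C@H](O)CC(=O)OC | starting material
12 | methyl (2S,3S)-3-hydroxy-2-methylbutanoate | COC(=O)[C@@H](C)[C@H](C)O | intermediate
13 | geranyl bromide, (2E)-1-bromo-3,7-dimethylocta-2,6-diene | CC(C)=CCC/C(C)=C/CBr | starting material
14 | methyl (2S,3S)-2-[(2E)-3,7-dimethylocta-2,6-dienyl]-3-hydroxy-2-methylbutanoate | COC(=O)[C@@](C)(C/C=C(\C)CCC=C(C)C)[C@H](C)O | intermediate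
15 | methyl (2S)-2-[(2E)-3,7-dimethylocta-2,6-dienyl]-2-methyl-3-oxobutanoate | COC(=O)[C@@](C)(C/C=C(\C)CCC=C(C)C)C(C)=O | intermediate
16 | methyl (2S)-2-[(2E)-3,7-dimethylocta-2,6-dienyl]-2-methyl-3,5-dioxohexanoate | COC(=O)[C@@](C)(C/C=C(\C)CCC=C(C)C)C(=O)CC(C)=O | intermediate
17 | dioxo acid (not isolated): (2S)-2-[(2E)-3,7-dimethylocta-2,6-dienyl]-2-methyl-3,5-dioxohexanoic acid | OC(=O)[C@@](C)(C/C=C(\C)CCC=C(C)C)C(=O)CC(C)=O | intermediate
18 | (3S)-3-[(2E)-3,7-dimethylocta-2,6-dienyl]-3,6-dimethyl-2H-pyran-2,4(3H)-dione | O=C1[C@@](C)(C/C=C(\C)CCC=C(C)C)C(=O)C=C(C)O1 | intermediate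
19 | copper enolate (not isolated): copper(I) C2-enolate of 8-butanoyl-5,7-bis(methoxymethoxy)-6-(3-methylbut-2-enyl)-3,4-dihydrocoumarin | CCCC(=O)c1c(OCOC)c(CC=C(C)C)c(OCOC)c2c1OC(O[Cu])=CC2 | intermediate
20 | acylated dihydrocoumarin (not isolated): 8-butanoyl-3-[(2S)-2-geranyl-2-methyl-3,5-dioxohexanoyl]-5,7-bis(methoxymethoxy)-6-(3-methylbut-2-enyl)-3,4-dihydro-2H-chromen-2-one, C3 epimers | CCCC(=O)c1c(OCOC)c(CC=C(C)C)c(OCOC)c2c1OC(=O)C(C2)C(=O)[C@@](C)(C/C=C(\C)CCC=C(C)C)C(=O)CC(C)=O | intermediate
21 | (4R)-2-acetyl-6-{[3-butanoyl-2-hydroxy-4,6-bis(methoxymethoxy)-5-(3-methylbut-2-enyl)phenyl]methyl}-4-[(2E)-3,7-dimethylocta-2,6-dienyl]-3,5-dihydroxy-4-methylcyclohexa-2,5-dien-1-one | CCCC(=O)c1c(OCOC)c(CC=C(C)C)c(OCOC)c(CC2=C(O)[C@@](C)(C/C=C(\C)CCC=C(C)C)C(O)=C(C(C)=O)C2=O)c1O | intermediate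
22 | (4R)-2-acetyl-6-{[3-butanoyl-2,4,6-trihydroxy-5-(3-methylbut-2-enyl)phenyl]methyl}-4-[(2E)-3,7-dimethylocta-2,6-dienyl]-3,5-dihydroxy-4-methylcyclohexa-2,5-dien-1-one | CCCC(=O)c1c(O)c(CC=C(C)C)c(O)c(CC2=C(O)[C@@](C)(C/C=C(\C)CCC=C(C)C)C(O)=C(C(C)=O)C2=O)c1O | target

**Totals and risks**

Total step count: 12. Longest linear sequence: 7 steps (steps 1–5, 11, 12; the branch of steps 6–10, 11, 12 is equally long).

Steps most likely to fail:

1. Step 11 (proposed method). The copper enolate may be protonated, or add to a second coumarin, faster than it acylates the neopentylic lactone carbonyl of 18; the second closure may stall at O-acylation or at a reversible aldol adduct. The fallback uses known reactions only, sets out from 18 and 7, and rejoins the route at 22. The lithium enolate of methyl acetate (LDA, THF, −78 °C) opens 18 at its lactone carbonyl by Claisen acylation to methyl (4S)-4-geranyl-4-methyl-3,5,7-trioxooctanoate F1. Sodium methoxide in methanol closes this by Dieckmann condensation to the acetylfilicinic acid (4R)-2-acetyl-4-geranyl-3,5-dihydroxy-4-methylcyclohexa-2,5-dien-1-one F2. Phenol 7 is freed of its MOM groups (HCl, MeOH) to 1-[2,4,6-trihydroxy-3-(3-methylbut-2-enyl)phenyl]butan-1-one F3. F2 and F3 are then joined with aqueous formaldehyde and catalytic base in the classical methylene-bridge condensation of filicinic acids with acylphloroglucinols, which should give 22 beside the two symmetrical dimers, to be separated by chromatography.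

2. Step 10. The free β-keto acid may decarboxylate during the cold acid work-up, or the chain may suffer retro-Claisen cleavage while the hindered ester is saponified. The fallback sets out from 15 and rejoins at 18 without any β-keto acid. The kinetic lithium enolate of 15 (LDA, THF, −78 °C) adds to acetaldehyde to give the aldol methyl (2S)-2-geranyl-5-hydroxy-2-methyl-3-oxohexanoate F4 (C5 epimers). This lactonises with loss of methanol (cat. K2CO3 or PPTS) to (3S)-3-geranyl-3,6-dimethyldihydro-2H-pyran-2,4(3H)-dione F5, an ordinary δ-lactone that needs no acyl activation. Mukaiyama dehydrogenation of the lithium enolate of F5 (LDA; N-tert-butylbenzenesulfinimidoyl chloride, −78 °C) introduces the C5=C6 double bond and gives 18.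

3. Step 4. Ortho-formylation may be slow because magnesium is held in the phenoxide–butanoyl chelate, and the hydroxymethyl intermediate may condense on to diarylmethanes. The fallback sets out from 7 and rejoins at 10 by a different ring construction. Esterification of 7 with propiolic acid (DCC, CH2Cl2, −20 → 0 °C) gives 2-butanoyl-3,5-bis(methoxymethoxy)-4-(3-methylbut-2-enyl)phenyl prop-2-ynoate F6. Gold(I)-catalysed intramolecular hydroarylation of the aryl propiolate (Ph3PAuNTf2, 1,2-dichloroethane) closes 6-endo at the only free ortho carbon and gives coumarin 10.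

Further compounds
F1 | step 11 | methyl (4S)-4-[(2E)-3,7-dimethylocta-2,6-dienyl]-4-methyl-3,5,7-trioxooctanoate | COC(=O)CC(=O)[C@@](C)(C/C=C(\C)CCC=C(C)C)C(=O)CC(C)=O
F2 | step 11 | (4R)-2-acetyl-4-[(2E)-3,7-dimethylocta-2,6-dienyl]-3,5-dihydroxy-4-methylcyclohexa-2,5-dien-1-one | O=C1C=C(O)[C@@](C)(C/C=C(\C)CCC=C(C)C)C(O)=C1C(C)=O
F3 | step 11 | 1-[2,4,6-trihydroxy-3-(3-methylbut-2-enyl)phenyl]butan-1-one | CCCC(=O)c1c(O)cc(O)c(CC=C(C)C)c1O
F4 | step 10 | methyl (2S)-2-[(2E)-3,7-dimethylocta-2,6-dienyl]-5-hydroxy-2-methyl-3-oxohexanoate (C5 epimers) | COC(=O)[C@@](C)(C/C=C(\C)CCC=C(C)C)C(=O)CC(C)O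
F5 | step 10 | (3S)-3-[(2E)-3,7-dimethylocta-2,6-dienyl]-3,6-dimethyldihydro-2H-pyran-2,4(3H)-dione (C6 epimers) | O=C1[C@@](C)(C/C=C(\C)CCC=C(C)C)C(=O)CC(C)O1
F6 | step 4 | 2-butanoyl-3,5-bis(methoxymethoxy)-4-(3-methylbut-2-enyl)phenyl prop-2-ynoate | CCCC(=O)c1c(OC(=O)C#C)cc(OCOC)c(CC=C(C)C)c1OCOC
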